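**Plan**

- Labels: ring A is the cyclohexadienone (C1 with the hexanoyl group, C2 enol carbon, C3 the quaternary carbon with methyl and prenyl, C4 enol carbon, C5 with the bridging CH2 C7, C6 the ring ketone). Ring B is the arene (C1' on C7, C2' OMe, C3' H, C4' OH, C5' hexanoyl, C6' OH).
- Retrosynthetic cuts, in order: the two O–MOM bonds on ring B; the bond from C3 to the prenyl CH2, which re-aromatises ring A; the C5–C7 bond; the C1'–C7 bond (via a formyl group); both aryl–hexanoyl bonds.
- Forward: both six-membered rings are bought as phloroglucinols, so no ring is formed. Each is hexanoylated; ring B is methylated at the C2' oxygen, formylated at C1', MOM-capped and turned into a benzylic bromide that C-benzylates ring A at C5. Prenylation at C3 and MOM removal finish the route.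
- Enabling feature: in the aromatic precursor every ring A carbon is substituted (C1 acyl, C3 methyl, C5 benzyl) and the ring B phenols are masked. The C4 phenolate of ring A can therefore keep a prenyl group on carbon only by dearomatising, and C3 (methyl) is far less shielded than C5 (2,6-disubstituted benzyl).
- Stereochemistry: the only stereocentre, C3 (S), is set in the key step by a chiral bisphosphine–palladium catalyst acting on a flat, achiral substrate. Being quaternary, it cannot epimerise afterwards.

Key step: step 10

Assumption: the sense of induction of the bisphosphine with this nucleophile cannot be derived from a model with certainty; the enantiomer of the DACH-phenyl ligand is chosen to deliver (S)-15.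

**Step 1**
Reactants: 1 phloroglucinol; 2 hexanoyl chloride
Product: 3 1-(2,4,6-trihydroxyphenyl)hexan-1-one
Conditions: AlCl3 (3.5 equiv), CH2Cl2/MeNO2, 0 °C → 40 °C; ice/aq. HCl
Reagents that add atoms: none
Why: Friedel–Crafts C-acylation of the strongly activated triol, which should stop at the mono-ketone because the chelated aryl ketone deactivates the ring.

**Step 2**
Reactants: 3 1-(2,4,6-trihydroxyphenyl)hexan-1-one
Product: 4 1-(2,6-dihydroxy-4-methoxyphenyl)hexan-1-one
Conditions: Me2SO4 (1.05 equiv), K2CO3 (1.1 equiv), acetone, rt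
Reagents that add atoms: dimethyl sulfate, COS(=O)(=O)OC
Why: Williamson O-methylation, selective because the hydroxyl para to the ketone is the most acidic and the only one not hydrogen-bonded to the carbonyl group.

**Step 3**
Reactants: 4 1-(2,6-dihydroxy-4-methoxyphenyl)hexan-1-one
Product: 6 3-hexanoyl-2,4-dihydroxy-6-methoxybenzaldehyde, via α-chloro ether 5 (not isolated)
Conditions: Cl2CHOMe (1.3 equiv), TiCl4 (3 equiv), CH2Cl2, −15 → 0 °C; then 1 M aq. HCl, rt
Reagents that add atoms: dichloromethyl methyl ether, COC(Cl)Cl; water, O
Why: Rieche formylation (electrophilic aromatic substitution by the TiCl4-activated dichloromethyl ether) at one of the two equivalent free ring carbons, the first formyl group deactivating the ring towards a second, followed by hydrolysis of α-chloro ether 5 on acidic work-up.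

**Step 4**
Reactants: 6 3-hexanoyl-2,4-dihydroxy-6-methoxybenzaldehyde
Product: 7 3-hexanoyl-6-methoxy-2,4-bis(methoxymethoxy)benzaldehyde
Conditions: NaH (2.3 equiv), DMF, 0 °C; MOMCl (2.5 equiv), 0 °C → rt
Reagents that add atoms: chloromethyl methyl ether, COCCl
Why: Williamson-type MOM protection, in which full deprotonation with NaH overcomes the chelation of both phenols to the neighbouring carbonyl groups.

**Step 5**
Reactants: 7 3-hexanoyl-6-methoxy-2,4-bis(methoxymethoxy)benzaldehyde
Product: 8 1-[3-(hydroxymethyl)-4-methoxy-2,6-bis(methoxymethoxy)phenyl]hexan-1-one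
Conditions: NaBH4 (0.6 equiv), THF/MeOH, −20 → 0 °C
Reagents that add atoms: none
Why: Chemoselective borohydride reduction, the aldehyde being far more electrophilic than the twisted aryl ketone flanked by two ortho alkoxy groups.

**Step 6**
Reactants: 8 1-[3-(hydroxymethyl)-4-methoxy-2,6-bis(methoxymethoxy)phenyl]hexan-1-one
Product: 9 1-[3-(bromomethyl)-4-methoxy-2,6-bis(methoxymethoxy)phenyl]hexan-1-one
Conditions: CBr4 (1.3 equiv), PPh3 (1.3 equiv), 2,6-lutidine (0.3 equiv), CH2Cl2, −20 → 0 °C; short silica plug, used at once
Reagents that add atoms: carbon tetrabromide, BrC(Br)(Br)Br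
Why: Appel bromination under neutral conditions that should spare the MOM acetals and the ketone; the electron-rich benzylic bromide is not stored.

**Step 7**
Reactants: 10 2-methylphloroglucinol; 2 hexanoyl chloride
Product: 11 1-(2,4,6-trihydroxy-3-methylphenyl)hexan-1-one
Conditions: AlCl3 (3.5 equiv), CH2Cl2/MeNO2, 0 °C → 40 °C; ice/aq. HCl
Reagents that add atoms: none
Why: Friedel–Crafts acylation at one of the two symmetry-equivalent free ring carbons, so a single regioisomer should result.

**Step 8**
Reactants: 11 1-(2,4,6-trihydroxy-3-methylphenyl)hexan-1-one; 9 1-[3-(bromomethyl)-4-methoxy-2,6-bis(methoxymethoxy)phenyl]hexan-1-one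
Product: 12 1-(3-{[3-hexanoyl-6-methoxy-2,4-bis(methoxymethoxy)phenyl]methyl}-2,4,6-trihydroxy-5-methylphenyl)hexan-1-one
Conditions: 11 (2 equiv), 1 M aq. KOH (2 equiv), THF, 0 °C; 9 (1 equiv) in THF dropwise, 0 °C → rt; aq. NH4Cl
Reagents that add atoms: none
Why: Alkali-mediated C-alkylation of an ambident acylphloroglucinol phenolate in a protic medium, where hydrogen bonding shields oxygen, the only unsubstituted ring carbon (C5) attacks the benzylic bromide, tautomerisation restores the arene, and the excess of 11 suppresses a second alkylation.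

**Step 9**
Reactants: 13 prenol
Product: 14 methyl 3-methylbut-2-en-1-yl carbonate
Conditions: ClCO2Me (1.2 equiv), pyridine (1.5 equiv), CH2Cl2, 0 °C → rt
Reagents that add atoms: methyl chloroformate, COC(=O)Cl
Why: O-acylation of a primary allylic alcohol with a chloroformate (carbonate formation), pyridine taking up the HCl.

**Step 10**
Reactants: 12 bis-MOM diarylmethane; 14 methyl 3-methylbut-2-en-1-yl carbonate
Product: 15 (4S)-2-hexanoyl-6-{[3-hexanoyl-6-methoxy-2,4-bis(methoxymethoxy)phenyl]methyl}-3,5-dihydroxy-4-methyl-4-(3-methylbut-2-en-1-yl)cyclohexa-2,5-dien-1-one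
Conditions: Pd2(dba)3·CHCl3 (2.5 mol %), DACH-phenyl Trost ligand [N,N'-(trans-cyclohexane-1,2-diyl)bis(2-(diphenylphosphanyl)benzamide), 7.5 mol %] as the enantiomer that leads to (S)-15, 14 (1.2 equiv), degassed 1,4-dioxane, 0 °C → rt, no added base
Reagents that add atoms: none
Why: Zerovalent palladium ionises carbonate 14 to a cationic 1,1-dimethylallyl complex of divalent palladium while the leaving group loses CO2 to give methoxide, which deprotonates the ring A C4 hydroxyl (para to the hexanoyl group, the most acidic site); the phenolate then attacks the unsubstituted allyl terminus through C3 on the face away from the metal and zerovalent palladium is released. The closest known reaction type is the palladium-catalysed asymmetric allylic alkylation (Tsuji–Trost) that dearomatises substituted 2-naphthols and phenols at a substituted ortho carbon, together with the racemic dearomative C-allylation of acylphloroglucinols. No ring closes; only the bond from C3 to the prenyl CH2 forms, and ring A remains as the enolised cyclohexadienone, whose vinylogous-acid stabilisation drives the reaction. The C3 stereocentre is under catalyst control, since 12 is flat and achiral and the chiral pocket of the bisphosphine around the allyl–phenolate ion pair decides which enantiotopic face of C3 meets the allyl terminus. The step needs C- over O-alkylation (an aryl prenyl ether of so acidic a phenol is re-ionised by palladium, so the irreversible C–C bond formation drains it), C3 over C5 and C1 (methyl is much smaller than the 2,6-disubstituted benzyl group, and the acyl-bearing C1 is not alkylated in such phenolates), linear over branched prenyl (a fully substituted nucleophilic carbon avoids the tertiary terminus, which would create two adjacent quaternary carbons) and ring A over ring B (the MOM caps leave ring B without a phenolate). Only a slight excess of 14 and a low temperature are used so that a second prenylation of the more acidic product at C5 should not compete.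

**Step 11**
Reactants: 15 bis-MOM ether of the target
Product: 16 (4S)-2-hexanoyl-6-[(3-hexanoyl-2,4-dihydroxy-6-methoxyphenyl)methyl]-3,5-dihydroxy-4-methyl-4-(3-methylbut-2-en-1-yl)cyclohexa-2,5-dien-1-one
Conditions: HCl (1 M in MeOH), 0 °C → rt; aq. NaHCO3 to pH 5
Reagents that add atoms: none
Why: Acid-catalysed acetal solvolysis (MOM cleavage), fast for aryl MOM ethers ortho to a carbonyl group and run cold and dilute so that the trisubstituted alkene is not protonated; the quaternary stereocentre has no epimerisable hydrogen.

**Compound list**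

1 | phloroglucinol (benzene-1,3,5-triol) | Oc1cc(O)cc(O)c1 | starting material
2 | hexanoyl chloride | CCCCCC(=O)Cl | starting material
3 | 1-(2,4,6-trihydroxyphenyl)hexan-1-one | CCCCCC(=O)c1c(O)cc(O)cc1O | intermediate
4 | 1-(2,6-dihydroxy-4-methoxyphenyl)hexan-1-one | CCCCCC(=O)c1c(O)cc(OC)cc1O | intermediate
5 | 1-{3-[chloro(methoxy)methyl]-2,6-dihydroxy-4-methoxyphenyl}hexan-1-one (racemic α-chloro ether, not isolated) | CCCCCC(=O)c1c(O)cc(OC)c(C(Cl)OC)c1O | intermediate
6 | 3-hexanoyl-2,4-dihydroxy-6-methoxybenzaldehyde | CCCCCC(=O)c1c(O)cc(OC)c(C=O)c1O | intermediate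
7 | 3-hexanoyl-6-methoxy-2,4-bis(methoxymethoxy)benzaldehyde | CCCCCC(=O)c1c(OCOC)cc(OC)c(C=O)c1OCOC | intermediate
8 | 1-[3-(hydroxymethyl)-4-methoxy-2,6-bis(methoxymethoxy)phenyl]hexan-1-one | CCCCCC(=O)c1c(OCOC)cc(OC)c(CO)c1OCOC | intermediate
9 | 1-[3-(bromomethyl)-4-methoxy-2,6-bis(methoxymethoxy)phenyl]hexan-1-one | CCCCCC(=O)c1c(OCOC)cc(OC)c(CBr)c1OCOC | intermediate
10 | 2-methylphloroglucinol (2-methylbenzene-1,3,5-triol) | Cc1c(O)cc(O)cc1O | starting material
11 | 1-(2,4,6-trihydroxy-3-methylphenyl)hexan-1-one | CCCCCC(=O)c1c(O)c(C)c(O)cc1O | intermediate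
12 | 1-(3-{[3-hexanoyl-6-methoxy-2,4-bis(methoxymethoxy)phenyl]methyl}-2,4,6-trihydroxy-5-methylphenyl)hexan-1-one (bis-MOM diarylmethane) | CCCCCC(=O)c1c(O)c(C)c(O)c(Cc2c(OC)cc(OCOC)c(C(=O)CCCCC)c2OCOC)c1O | intermediate
13 | prenol (3-methylbut-2-en-1-ol) | CC(C)=CCO | starting material
14 | methyl 3-methylbut-2-en-1-yl carbonate (prenyl methyl carbonate) | COC(=O)OCC=C(C)C | intermediate
15 | (4S)-2-hexanoyl-6-{[3-hexanoyl-6-methoxy-2,4-bis(methoxymethoxy)phenyl]methyl}-3,5-dihydroxy-4-methyl-4-(3-methylbut-2-en-1-yl)cyclohexa-2,5-dien-1-one (bis-MOM ether of the target) | CCCCCC(=O)C1=C(O)[C@@](C)(CC=C(C)C)C(O)=C(Cc2c(OC)cc(OCOC)c(C(=O)CCCCC)c2OCOC)C1=O | intermediate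
16 | (4S)-2-hexanoyl-6-[(3-hexanoyl-2,4-dihydroxy-6-methoxyphenyl)methyl]-3,5-dihydroxy-4-methyl-4-(3-methylbut-2-en-1-yl)cyclohexa-2,5-dien-1-one | CCCCCC(=O)C1=C(O)[C@@](C)(CC=C(C)C)C(O)=C(Cc2c(OC)cc(O)c(C(=O)CCCCC)c2O)C1=O | target

**Step count**

Total step count: 11. Longest linear sequence: 9 steps (steps 1, 2, 3, 4, 5, 6, 8, 10 and 11, from phloroglucinol); steps 7 and 9 are side branches.

**Steps most likely to fail**

Step 10. Enantioface discrimination at C3 may be insufficient, or prenyl transfer may drift to C5, to oxygen or to a second alkylation of the product. The fallback sets out from 12 and comes back at 15 by chiral ion-pair phase-transfer alkylation instead of π-allyl chemistry. 12 would be treated with prenyl bromide (1.1 equiv), CsOH·H2O and 10 mol % N-(9-anthracenylmethyl)cinchonidinium bromide (or its cinchoninium pseudo-enantiomer, whichever gives the S sense) in toluene/CHCl3 at −40 °C. This is a known mode of asymmetric dearomative alkylation of acylphloroglucinol phenolates, and direct displacement gives the linear prenyl group. The fallback makes no compound outside the list (F0).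

Step 8. O-benzylation, hydrolysis of the labile bromide or double alkylation may outrun C-benzylation at C5. The fallback sets out from alcohol 8 and 11, bypasses bromide 9, and comes back at 12. 8 and 11 (1.5 equiv) would be stirred in 1,1,1,3,3,3-hexafluoropropan-2-ol at rt, where the solvent ionises the trialkoxybenzylic alcohol and the cation is trapped by C5 of neutral 11 in a dehydrative Friedel–Crafts benzylation without base or halide. No compound outside the list is made (F0).

Step 11. Acid may cyclise the prenyl chain onto a neighbouring enol oxygen before both acetals are gone, or cleavage may stall at the mono-MOM stage. The fallback sets out from 6 and comes back at 16 with fluoride-labile SEM groups in place of MOM. 6 would be protected (SEMCl, NaH, DMF) to the bis-SEM aldehyde F1, reduced (NaBH4, −20 °C) to the benzylic alcohol F2, and brominated (CBr4, PPh3) to the bromide F3. F3 would be coupled with 11 (aq. KOH, THF) to the bis-SEM diarylmethane F4 and prenylated with 14 under the conditions of step 10 to the bis-SEM dienone F5. The SEM groups would then be removed without acid by nBu4NF in THF/DMPU at 45 °C, giving 16.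

**Further compounds**

F0 | step 10 | none | none
F0 | step 8 | none | none
F1 | step 11 | 3-hexanoyl-6-methoxy-2,4-bis{[2-(trimethylsilyl)ethoxy]methoxy}benzaldehyde | CCCCCC(=O)c1c(OCOCC[Si](C)(C)C)cc(OC)c(C=O)c1OCOCC[Si](C)(C)C
F2 | step 11 | 1-(3-(hydroxymethyl)-4-methoxy-2,6-bis{[2-(trimethylsilyl)ethoxy]methoxy}phenyl)hexan-1-one | CCCCCC(=O)c1c(OCOCC[Si](C)(C)C)cc(OC)c(CO)c1OCOCC[Si](C)(C)C
F3 | step 11 | 1-(3-(bromomethyl)-4-methoxy-2,6-bis{[2-(trimethylsilyl)ethoxy]methoxy}phenyl)hexan-1-one | CCCCCC(=O)c1c(OCOCC[Si](C)(C)C)cc(OC)c(CBr)c1OCOCC[Si](C)(C)C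
F4 | step 11 | 1-(3-{[3-hexanoyl-6-methoxy-2,4-bis{[2-(trimethylsilyl)ethoxy]methoxy}phenyl]methyl}-2,4,6-trihydroxy-5-methylphenyl)hexan-1-one | CCCCCC(=O)c1c(O)c(C)c(O)c(Cc2c(OC)cc(OCOCC[Si](C)(C)C)c(C(=O)CCCCC)c2OCOCC[Si](C)(C)C)c1O
F5 | step 11 | (4S)-2-hexanoyl-6-{[3-hexanoyl-6-methoxy-2,4-bis{[2-(trimethylsilyl)ethoxy]methoxy}phenyl]methyl}-3,5-dihydroxy-4-methyl-4-(3-methylbut-2-en-1-yl)cyclohexa-2,5-dien-1-one | CCCCCC(=O)C1=C(O)[C@@](C)(CC=C(C)C)C(O)=C(Cc2c(OC)cc(OCOCC[Si](C)(C)C)c(C(=O)CCCCC)c2OCOCC[Si](C)(C)C)C1=O
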